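(All constants stand for no real mixture; the run is a simulation.)

We want to know how much intermediate stands at the end of three flasks that differ in their charge of starting material, and how that row runs.

| setting | winter | autumn | noon |
|---|---|---|---|
| starting material | 0.15 M | 0.30 M | 0.60 M |
| partner | 0.450 M | 0.450 M | 0.450 M |
| time | 6.0 d | 6.0 d | 6.0 d |

    intermediate → product (k1 = 6.4 × 10⁻⁶ /s)
    2 partner → homo dimer (k2 = 2.7 × 10⁻⁵ /M/s)
    starting material + partner → intermediate + by-product (k3 = 8.4 × 10⁻⁵ /M/s)

1. [intermediate] at the end for winter, autumn, noon, in this order
2. the course of these numbers from the first flask to the last (falls, then rises / rises all the way / rises, then falls / falls all the way / hardly changes)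

Which constants must we know well? The two partner steps share out the partner: at the start of noon the cross reaction takes a fraction 0.675 of it, and raising 8.4 × 10⁻⁵ /M/s by 50.0% moves this to 0.757, a small shift. The decay constant 6.4 × 10⁻⁶ /s is different, since it sits in an exponent: the same error shrinks whatever stands unfed at half time by a factor 2.29, so it matters more.

Control changes hands when the making of intermediate falls below its using up. From there on, we reckon with the second-half survival 0.190, the fraction of the intermediate present at half time that is still there at the end if none is made meanwhile.

At noon the partner starts with a half-life near 0.107 d, shorter than half the run, so we expect noon to end on survival. If the whole noon partner charge went at the very start in that share, the intermediate so made would leave 1.83% of the noon charge, a rough figure. For winter and autumn we stop here, since we cannot size by hand the feed that lingers after half time.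

The forecast says 0.0097 M, 0.017 M, 0.016 M, so rises, then falls, on the ground that “the middle flask, whose partner lingers in a slow tail, ends slightly highest”. Its noon figure is 2.67% of the charge, above ours.

The flasks give 0.00964 M, 0.0172 M, 0.0155 M: rises, then falls, with the turn at a starting material concentration of 0.34 M.

At noon the cross reaction ran while partner, the limiting reagent, stood, and by 3.00 d partner was down to 0.113% of its charge with intermediate at 13.4% of the starting material charged; survival carries that to 2.55%, and the noon flask shows 2.58%. In winter, with partner still at 9.62% of its charge at half time, survival carries 24.5% to 4.66% against 6.42% found, and intermediate made after half time and still there at the end accounts for the difference of 1.8 percentage points.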